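**Retrosynthetic overview**
1. Target 30 comes from triol 26 by C13 acetylation and C8 angeloylation; 26 comes from the silylated macrocycle 25.
2. 25 is cut at the C5=C6 enol-ether alkene, which joins the aldehyde carbon on quaternary C4 to the γ-carbon C6 of the butenolide and lies in the ten-membered carbocycle C1–C10; the precursor is seco aldehyde 22 (carbocycle, last ring).
3. 22 comes from 2-silylfuran 19: silicon on C12 decides where the lactone carbonyl appears (butenolide, second ring), and the vinyl group on C4 is the latent C5 aldehyde.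
4. 19 comes from furyl dithiane 14 and epoxide 6 (C8–C9 bond); C8 is then set by asymmetric transfer hydrogenation.
5. 6 comes from (S)-linalool 1 by allylic oxidation and Sharpless epoxidation–cyclisation (oxolane, first ring; C4 from 1, C1 and C10 from the tartrate).

Key step: step 15

Numbering: germacrane numbering is used throughout (C1 and C4 oxolane carbons, C6/C7/C11/C12 butenolide, C8 and C10 carbinols, C13 oxymethyl).

Remark on the chemistry: the SMILES is read literally as 1S,4S,8S,10R, which puts C5 and C10 on opposite faces of the oxolane (C10 cis to the C4 methyl), so the carbocycle bridges the oxolane in the in,out sense; every intermediate is drawn with exactly this configuration, and the strain this implies falls on step 15.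

**Step 1**
Reactants: 1 (S)-linalool
Product: 2 (2E,6S)-2,6-dimethylocta-2,7-diene-1,6-diol [(S)-8-hydroxylinalool]
Conditions: SeO2 (cat.), t-BuOOH, salicylic acid (cat.), CH2Cl2, rt
Reagents that add atoms: tert-butyl hydroperoxide, CC(C)(C)OO
Why: SeO2 allylic oxidation (ene reaction then 2,3-sigmatropic shift) is selective for the (E)-methyl group of the trisubstituted alkene and should leave the tertiary vinyl carbinol and its stereocentre untouched.

**Step 2**
Reactants: 2 (S)-8-hydroxylinalool
Product: 4 (2R)-2-[(2S,5S)-5-ethenyl-5-methyloxolan-2-yl]propane-1,2-diol, via epoxy diol 3 (not isolated)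
Conditions: Ti(OiPr)4, D-(−)-diethyl tartrate, t-BuOOH, 4 Å MS, CH2Cl2, −20 °C; then CSA (cat.), 0 °C to rt
Reagents that add atoms: tert-butyl hydroperoxide, CC(C)(C)OO
Why: Sharpless asymmetric epoxidation with the D-tartrate should give the (2R,3R)-epoxide, which fixes C10, and the C4 hydroxyl then opens it at the secondary carbon by 5-exo-tet attack with inversion, which sets C1 as S; C4 is carried over from 1.

**Step 3**
Reactants: 4 oxolane diol
Product: 6 (2S,5S)-2-ethenyl-2-methyl-5-[(2R)-2-methyloxiran-2-yl]oxolane, via primary tosylate 5 (not isolated)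
Conditions: NaH, N-tosylimidazole, THF, 0 °C to rt
Reagents that add atoms: none
Why: Selective sulfonylation of the primary hydroxyl and intramolecular Williamson closure by the tertiary alkoxide give the 2,2-disubstituted epoxide; no bond to C10 is broken, so its configuration is kept.

**Step 4**
Reactants: 7 furan-3-ylmethanol
Product: 8 tert-butyl(furan-3-ylmethoxy)dimethylsilane
Conditions: TBSCl, imidazole, DMF, rt
Reagents that add atoms: tert-butyldimethylsilyl chloride, CC(C)(C)[Si](C)(C)Cl
Why: Standard silylation of a primary alcohol.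

**Step 5**
Reactants: 8 silyl ether
Product: 10 [2-(tert-butyldimethylsilyl)furan-3-yl]methanol, via 2-lithiofuran 9 (not isolated)
Conditions: n-BuLi, HMPA, THF, −78 to 0 °C; aq NH4Cl
Reagents that add atoms: none
Why: Lithiation at C2, between the ring oxygen and the silyloxymethyl group, is followed by a 1,4 O-to-C silyl shift (retro-Brook rearrangement), which places silicon on the future C12 and frees the C13 hydroxyl.

**Step 6**
Reactants: 10 2-silylfuran alcohol
Product: 12 5-(tert-butyldimethylsilyl)-4-(hydroxymethyl)furan-3-carbaldehyde, via dilithio species 11 (not isolated)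
Conditions: n-BuLi (2.2 equiv), DME, 0 °C; then DMF, −78 to 0 °C
Reagents that add atoms: N,N-dimethylformamide, CN(C)C=O
Why: Alkoxide-directed ortho-lithiation goes to C4 because C2 is blocked by silicon, and formylation of the aryllithium with DMF introduces C8 on the future C7.

**Step 7**
Reactants: 12 hydroxy aldehyde
Product: 13 [2-(tert-butyldimethylsilyl)-4-(1,3-dithian-2-yl)furan-3-yl]methanol
Conditions: HS(CH2)3SH, MgBr2·OEt2, Et2O, rt
Reagents that add atoms: propane-1,3-dithiol, SCCCS
Why: Mild Lewis-acid dithioacetalisation converts the aldehyde (or its lactol form) into the dithiane without protodesilylation of the furan.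

**Step 8**
Reactants: 13 dithiane alcohol
Product: 14 tert-butyl{[2-(tert-butyldimethylsilyl)-4-(1,3-dithian-2-yl)furan-3-yl]methoxy}dimethylsilane
Conditions: TBSCl, imidazole, DMF, rt
Reagents that add atoms: tert-butyldimethylsilyl chloride, CC(C)(C)[Si](C)(C)Cl
Why: Standard silylation; C13 is carried as a silyl ether because an ester there would be lost from the later silyloxyfuran.

**Step 9**
Reactants: 14 furyl dithiane; 6 epoxide
Product: 16 (2R)-1-{2-[5-(tert-butyldimethylsilyl)-4-(tert-butyldimethylsilyloxymethyl)furan-3-yl]-1,3-dithian-2-yl}-2-[(2S,5S)-5-ethenyl-5-methyloxolan-2-yl]propan-2-ol, via lithiated dithiane 15 (not isolated)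
Conditions: n-BuLi, THF, −78 to −30 °C; then 6, HMPA, −30 °C to rt
Reagents that add atoms: none
Why: Corey–Seebach umpolung: the aryl-stabilised dithianyl anion opens the epoxide at its CH2 terminus (SN2) and forms the C8–C9 bond, leaving the C10 carbinol untouched.

**Step 10**
Reactants: 16 dithiane alcohol
Product: 17 (3R)-1-[5-(tert-butyldimethylsilyl)-4-(tert-butyldimethylsilyloxymethyl)furan-3-yl]-3-[(2S,5S)-5-ethenyl-5-methyloxolan-2-yl]-3-hydroxybutan-1-one
Conditions: MeI, CaCO3, MeCN–H2O (9:1), 45 °C
Reagents that add atoms: water, O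
Why: S-Methylation and buffered hydrolysis unmask the C8 ketone without oxidants or mercury salts, which the electron-rich silylfuran would not tolerate.

**Step 11**
Reactants: 17 β-hydroxy ketone
Product: 18 (1S,3R)-1-[5-(tert-butyldimethylsilyl)-4-(tert-butyldimethylsilyloxymethyl)furan-3-yl]-3-[(2S,5S)-5-ethenyl-5-methyloxolan-2-yl]butane-1,3-diol
Conditions: RuCl[(S,S)-TsDPEN](p-cymene) (cat.), HCO2H–Et3N (5:2), CH2Cl2, rt
Reagents that add atoms: none
Why: Noyori asymmetric transfer hydrogenation of a heteroaryl alkyl ketone: the (S,S) catalyst, which gives (S)-carbinols from aryl alkyl ketones, should place the furan under the arene ligand and set C8 as S by reagent control, without touching the vinyl group.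

**Step 12**
Reactants: 18 diol
Product: 19 8,10-bis(triethylsilyl) ether of 18
Conditions: TESOTf, 2,6-lutidine, CH2Cl2, −78 to 0 °C
Reagents that add atoms: triethylsilyl trifluoromethanesulfonate, CC[Si](CC)(CC)OS(=O)(=O)C(F)(F)F
Why: Silyl triflate silylates the secondary and the tertiary hydroxyl together; the C10 hydroxyl must be masked because it would otherwise be silylated in step 15, and the free C8 hydroxyl would compete for the lactone.

**Step 13**
Reactants: 19 2-silylfuran
Product: 20 3-(tert-butyldimethylsilyloxymethyl)-4-{(1S,3R)-3-[(2S,5S)-5-ethenyl-5-methyloxolan-2-yl]-1,3-bis(triethylsilyloxy)butyl}furan-2(5H)-one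
Conditions: AcOOH (in AcOH), NaOAc, CH2Cl2, 0 °C; then Et3N (cat.), rt
Reagents that add atoms: peracetic acid, CC(=O)OO
Why: Peracid oxidation of a 2-silylfuran (Kuwajima-type): attack at the silicon-bearing carbon, a 1,2-shift of silicon to oxygen and hydrolysis should put the carbonyl on C12 and a CH2 at C6, so the regiochemistry is fixed by where silicon sits.

**Step 14**
Reactants: 20 vinyl butenolide
Product: 22 (2S,5S)-5-{(2R,4S)-4-[4-(tert-butyldimethylsilyloxymethyl)-5-oxo-2,5-dihydrofuran-3-yl]-2,4-bis(triethylsilyloxy)butan-2-yl}-2-methyloxolane-2-carbaldehyde (seco aldehyde butenolide), via vicinal diol 21 (not isolated)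
Conditions: OsO4 (cat.), NaIO4, 2,6-lutidine, dioxane–H2O (3:1), rt
Reagents that add atoms: osmium tetroxide (catalytic oxygen carrier), O=[Os](=O)(=O)=O; sodium periodate, [Na+].[O-]I(=O)(=O)=O
Why: Lemieux–Johnson cleavage: OsO4 dihydroxylates only the monosubstituted alkene, the tetrasubstituted electron-poor butenolide alkene being inert, and periodate cleaves the diol to the C5 aldehyde, which has no α-hydrogen.

**Step 15**
Reactants: 22 seco aldehyde butenolide
Product: 25 (1S,2E,8S,10R,11S)-6-(tert-butyldimethylsilyloxymethyl)-1,10-dimethyl-8,10-bis(triethylsilyloxy)-4,14-dioxatricyclo[9.2.1.0(3,7)]tetradeca-2,6-dien-5-one, via 2-silyloxyfuran 23 (not isolated), via silylated aldol 24 (not isolated)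
Conditions: 22 added by syringe pump to TBSOTf, i-Pr2NEt, CH2Cl2, −20 °C to rt (final concentration about 1 mM); then DBU, rt
Reagents that add atoms: none
Why: TBSOTf and i-Pr2NEt turn the butenolide into the aromatic 2-silyloxyfuran 23 by soft enolisation at C6, whose C6 terminus adds to the TBSOTf-activated, non-enolisable C5 aldehyde to give the silylated aldol 24, and DBU then removes the C6 proton again and expels the C5 silanolate (E1cB) to leave the C5=C6 alkene of 25. The closest known reaction type is the one-pot silyl triflate/amine/DBU condensation of 2(5H)-furanones with aldehydes to γ-ylidenebutenolides (vinylogous Mukaiyama aldol then elimination), run here within one molecule. The ten-membered carbocycle closes in a 10-(enolendo)-exo-trig mode, with the nucleophilic C6=C7 enol bond inside the new ring and the aldehyde oxygen outside it. No stereocentre is formed, since the C5 and C6 centres of 24 are erased on elimination; only the alkene geometry is set, and C4 syn to C7 (5E) is favoured, though not strictly enforced, because the other isomer would hold a trans double bond in the bridged medium ring. γ-Attack is secured by the substituent on C11, which blocks the α-carbon, and C6 is preferred over the also vinylogous C8–H because only C6 deprotonation gives a furan; ring closure over oligomerisation rests on dilution alone. The closure has to join C5 and C10 across opposite faces of the oxolane, and this strain is the main exposure of the route.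

**Step 16**
Reactants: 25 silylated macrocycle
Product: 26 (1S,2E,8S,10R,11S)-8,10-dihydroxy-6-(hydroxymethyl)-1,10-dimethyl-4,14-dioxatricyclo[9.2.1.0(3,7)]tetradeca-2,6-dien-5-one
Conditions: HF·pyridine, pyridine, THF, 0 °C to rt
Reagents that add atoms: none
Why: Buffered fluoride desilylation removes the primary TBS and both TES ethers under weakly acidic conditions that the enol lactone should tolerate.

**Step 17**
Reactants: 26 triol
Product: 27 13-O-acetate of 26
Conditions: AcCl, 2,4,6-collidine, CH2Cl2, −78 °C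
Reagents that add atoms: acetyl chloride, CC(Cl)=O
Why: Kinetic acylation with a hindered pyridine base is selective for the primary C13 hydroxyl over the ring-flanked secondary C8 and tertiary C10 hydroxyls.

**Step 18**
Reactants: 27 13-acetate; 28 angelic acid [(2Z)-2-methylbut-2-enoic acid]
Product: 30 target [(1S,2E,8S,10R,11S)-6-(acetyloxymethyl)-10-hydroxy-1,10-dimethyl-5-oxo-4,14-dioxatricyclo[9.2.1.0(3,7)]tetradeca-2,6-dien-8-yl (2Z)-2-methylbut-2-enoate], via mixed anhydride 29 (not isolated)
Conditions: 28, 2,4,6-Cl3C6H2COCl, Et3N, toluene, rt; then 27, toluene, 75 °C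
Reagents that add atoms: none
Why: Yamaguchi esterification: the alcohol attacks the less hindered angeloyl carbonyl of the mixed anhydride, and without a nucleophilic catalyst the Z-alkene should not isomerise to the tiglate; the tertiary C10 hydroxyl does not react.

**Compound list**
1 | (S)-linalool | CC(C)=CCC[C@@](C)(C=C)O | starting material
2 | (2E,6S)-2,6-dimethylocta-2,7-diene-1,6-diol | OC/C(C)=C/CC[C@@](C)(C=C)O | intermediate
3 | (3S)-5-[(2R,3R)-3-(hydroxymethyl)-3-methyloxiran-2-yl]-3-methylpent-1-en-3-ol | OC[C@@]1(C)O[C@@H]1CC[C@@](C)(C=C)O | intermediate (not isolated)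
4 | (2R)-2-[(2S,5S)-5-ethenyl-5-methyloxolan-2-yl]propane-1,2-diol | OC[C@@](C)(O)[C@@H]1CC[C@@](C)(C=C)O1 | intermediate
5 | primary tosylate of 4 | Cc1ccc(cc1)S(=O)(=O)OC[C@@](C)(O)[C@@H]1CC[C@@](C)(C=C)O1 | intermediate (not isolated)
6 | (2S,5S)-2-ethenyl-2-methyl-5-[(2R)-2-methyloxiran-2-yl]oxolane | C1O[C@@]1(C)[C@@H]2CC[C@@](C)(C=C)O2 | intermediate
7 | furan-3-ylmethanol | OCc1ccoc1 | starting material
8 | tert-butyl(furan-3-ylmethoxy)dimethylsilane | CC(C)(C)[Si](C)(C)OCc1ccoc1 | intermediate
9 | 2-lithio derivative of 8 | [Li]c1occc1CO[Si](C)(C)C(C)(C)C | intermediate (not isolated)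
10 | [2-(tert-butyldimethylsilyl)furan-3-yl]methanol | OCc1ccoc1[Si](C)(C)C(C)(C)C | intermediate
11 | lithium [2-(tert-butyldimethylsilyl)-4-lithiofuran-3-yl]methanolate | [Li]OCc1c([Li])coc1[Si](C)(C)C(C)(C)C | intermediate (not isolated)
12 | 5-(tert-butyldimethylsilyl)-4-(hydroxymethyl)furan-3-carbaldehyde | OCc1c(C=O)coc1[Si](C)(C)C(C)(C)C | intermediate
13 | [2-(tert-butyldimethylsilyl)-4-(1,3-dithian-2-yl)furan-3-yl]methanol | OCc1c(C2SCCCS2)coc1[Si](C)(C)C(C)(C)C | intermediate
14 | tert-butyl{[2-(tert-butyldimethylsilyl)-4-(1,3-dithian-2-yl)furan-3-yl]methoxy}dimethylsilane | CC(C)(C)[Si](C)(C)OCc1c(C2SCCCS2)coc1[Si](C)(C)C(C)(C)C | intermediate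
15 | 2-lithio-1,3-dithiane derived from 14 | CC(C)(C)[Si](C)(C)OCc1c(C2([Li])SCCCS2)coc1[Si](C)(C)C(C)(C)C | intermediate (not isolated)
16 | C8 dithiane, C10 alcohol (name in step 9) | CC(C)(C)[Si](C)(C)OCc1c(C2(C[C@@](C)(O)[C@@H]3CC[C@@](C)(C=C)O3)SCCCS2)coc1[Si](C)(C)C(C)(C)C | intermediate
17 | C8 ketone (name in step 10) | CC(C)(C)[Si](C)(C)OCc1c(C(=O)C[C@@](C)(O)[C@@H]2CC[C@@](C)(C=C)O2)coc1[Si](C)(C)C(C)(C)C | intermediate
18 | (8S,10R)-diol (name in step 11) | CC(C)(C)[Si](C)(C)OCc1c([C@@H](O)C[C@@](C)(O)[C@@H]2CC[C@@](C)(C=C)O2)coc1[Si](C)(C)C(C)(C)C | intermediate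
19 | 8,10-bis(triethylsilyl) ether of 18 | CC[Si](CC)(CC)O[C@H](c1coc([Si](C)(C)C(C)(C)C)c1CO[Si](C)(C)C(C)(C)C)C[C@@](C)(O[Si](CC)(CC)CC)[C@@H]2CC[C@@](C)(C=C)O2 | intermediate
20 | vinyl butenolide (name in step 13) | CC[Si](CC)(CC)O[C@H](C1=C(CO[Si](C)(C)C(C)(C)C)C(=O)OC1)C[C@@](C)(O[Si](CC)(CC)CC)[C@@H]2CC[C@@](C)(C=C)O2 | intermediate
21 | vicinal diol from the vinyl group of 20 (mixture at the new carbinol) | CC[Si](CC)(CC)O[C@H](C1=C(CO[Si](C)(C)C(C)(C)C)C(=O)OC1)C[C@@](C)(O[Si](CC)(CC)CC)[C@@H]2CC[C@@](C)(C(O)CO)O2 | intermediate (not isolated)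
22 | seco aldehyde butenolide (name in step 14) | CC[Si](CC)(CC)O[C@H](C1=C(CO[Si](C)(C)C(C)(C)C)C(=O)OC1)C[C@@](C)(O[Si](CC)(CC)CC)[C@@H]2CC[C@@](C)(C=O)O2 | intermediate
23 | 2-(tert-butyldimethylsilyloxy)furan derived from 22 | CC[Si](CC)(CC)O[C@H](c1coc(O[Si](C)(C)C(C)(C)C)c1CO[Si](C)(C)C(C)(C)C)C[C@@](C)(O[Si](CC)(CC)CC)[C@@H]2CC[C@@](C)(C=O)O2 | intermediate (not isolated)
24 | macrocyclic C5-silyloxy aldol (mixture at C5 and C6) | CC[Si](CC)(CC)O[C@H]1C[C@@](C)(O[Si](CC)(CC)CC)[C@@H]2CC[C@@](C)(C(O[Si](C)(C)C(C)(C)C)C3OC(=O)C(CO[Si](C)(C)C(C)(C)C)=C31)O2 | intermediate (not isolated)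
25 | silylated macrocyclic enol lactone (name in step 15) | CC[Si](CC)(CC)O[C@H]1C[C@@](C)(O[Si](CC)(CC)CC)[C@@H]2CC[C@@](C)(/C=C3/OC(=O)C(CO[Si](C)(C)C(C)(C)C)=C31)O2 | intermediate
26 | triol (name in step 16) | O[C@H]1C[C@@](C)(O)[C@@H]2CC[C@@](C)(/C=C3/OC(=O)C(CO)=C31)O2 | intermediate
27 | 13-O-acetate of 26 | O[C@H]1C[C@@](C)(O)[C@@H]2CC[C@@](C)(/C=C3/OC(=O)C(COC(C)=O)=C31)O2 | intermediate
28 | angelic acid | C/C=C(/C)C(O)=O | starting material
29 | angelic 2,4,6-trichlorobenzoic anhydride | C/C=C(/C)C(=O)OC(=O)c1c(Cl)cc(Cl)cc1Cl | intermediate (not isolated)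
30 | CNP0162854.1 | C/C=C(/C)C(=O)O[C@H]1C[C@@](C)(O)[C@@H]2CC[C@@](C)(/C=C3/OC(=O)C(COC(C)=O)=C31)O2 | target

**Step count**
Total: 18 steps. Longest linear sequence: 15 steps (7 to 30, steps 4–18); 13 steps from 1.

**Steps most likely to fail**

Step 15. The intramolecular addition may lose to intermolecular aldol addition (dimers and oligomers), or the closed aldol may fail to lose silanol, because the chain must close a strained bridged medium ring across opposite faces of the oxolane. Ionisation of the C13 silyl ether from the silyloxyfuran and epimerisation at C8 on long exposure to DBU are further hazards. Fallback, from 20 back to 25, replaces the aldol by a phosphorus-driven olefination at the same bond. 20 would be taken through its silyloxyfuran (TBSOTf, Et3N, CH2Cl2, −78 °C) and NBS to the γ-bromobutenolide F1. Michaelis–Arbuzov reaction with P(OMe)3 in toluene at 80 °C would give the C6 dimethyl phosphonate F2. Cleavage of the vinyl group as in step 14 would give the aldehyde phosphonate F3. Slow addition of F3 to LiCl and i-Pr2NEt in MeCN at high dilution would close the ring by intramolecular Horner–Wadsworth–Emmons olefination, as known for 3-phosphorylphthalides, and give 25; irreversible loss of phosphate would pay for the strain.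

Step 9. The SN2 opening may be too slow, since a hindered tertiary dithianyl anion must attack a neopentyl-like epoxide terminus; proton transfer or metalation of the furan C6–H could take over. Fallback, from 6 back to 17, moves the umpolung to the unhindered parent dithiane. 2-Lithio-1,3-dithiane (THF, HMPA) would open 6 to the hydroxy dithiane F4. MeI and CaCO3 in aqueous MeCN would give the β-hydroxy aldehyde F5. Addition of excess dilithio species 11 (from 10, DME, −78 °C) would give the triol F6 as both C8 epimers. TBSCl and imidazole would silylate the primary hydroxyl to give the silyl ether F7, and MnO2 would oxidise the furyl carbinol to 17.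

Step 13. The peracid may attack the unsubstituted C6 side or cleave the ring to an enedione instead of attacking the hindered silicon-bearing C12. Fallback, from 19 back to 20, uses cycloaddition in place of electrophilic attack. Singlet oxygen (O2, hν, tetraphenylporphyrin, CH2Cl2, −78 °C) would add across C6 and C12, and silyl migration in the endoperoxide would give the 5-hydroxybutenolide F8 with the carbonyl at C12. NaBH4 in MeOH at 0 °C with a mildly acidic work-up would reduce the masked C6 aldehyde and relactonise to 20.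

**Further compounds**
F1 | step 15 | C6-bromo derivative of 20 (5-bromofuran-2(5H)-one, mixture at C6) | CC[Si](CC)(CC)O[C@H](C1=C(CO[Si](C)(C)C(C)(C)C)C(=O)OC1Br)C[C@@](C)(O[Si](CC)(CC)CC)[C@@H]2CC[C@@](C)(C=C)O2
F2 | step 15 | C6 dimethyl phosphonate of 20 | CC[Si](CC)(CC)O[C@H](C1=C(CO[Si](C)(C)C(C)(C)C)C(=O)OC1P(=O)(OC)OC)C[C@@](C)(O[Si](CC)(CC)CC)[C@@H]2CC[C@@](C)(C=C)O2
F3 | step 15 | C6 dimethyl phosphonate of 22 (aldehyde phosphonate) | CC[Si](CC)(CC)O[C@H](C1=C(CO[Si](C)(C)C(C)(C)C)C(=O)OC1P(=O)(OC)OC)C[C@@](C)(O[Si](CC)(CC)CC)[C@@H]2CC[C@@](C)(C=O)O2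
F4 | step 9 | (2R)-1-(1,3-dithian-2-yl)-2-[(2S,5S)-5-ethenyl-5-methyloxolan-2-yl]propan-2-ol | S1CCCSC1C[C@@](C)(O)[C@@H]2CC[C@@](C)(C=C)O2
F5 | step 9 | (3R)-3-[(2S,5S)-5-ethenyl-5-methyloxolan-2-yl]-3-hydroxybutanal | O=CC[C@@](C)(O)[C@@H]1CC[C@@](C)(C=C)O1
F6 | step 9 | triol, C13-desilyl analogue of 18 as both C8 epimers | OCc1c(C(O)C[C@@](C)(O)[C@@H]2CC[C@@](C)(C=C)O2)coc1[Si](C)(C)C(C)(C)C
F7 | step 9 | C13 tert-butyldimethylsilyl ether of F6 (18 as both C8 epimers) | CC(C)(C)[Si](C)(C)OCc1c(C(O)C[C@@](C)(O)[C@@H]2CC[C@@](C)(C=C)O2)coc1[Si](C)(C)C(C)(C)C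
F8 | step 13 | C6-hydroxy derivative of 20 (5-hydroxyfuran-2(5H)-one, mixture at C6) | CC[Si](CC)(CC)O[C@H](C1=C(CO[Si](C)(C)C(C)(C)C)C(=O)OC1O)C[C@@](C)(O[Si](CC)(CC)CC)[C@@H]2CC[C@@](C)(C=C)O2
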